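All runs stem from a simulated flask for an exercise.

**The choice.** Track free Q against Z at every sampling: the next flasks must choose between more Q and more time.

common to all: G 48 mM
- Saturday's: Q 0.91 equiv; run made earlier
- Wednesday's: Q 2 equiv; run made earlier
- Friday's: Q 3.5 equiv; run made earlier
- south: Q 1.00 equiv; time 6.0 d
- south-east: Q 3.00 equiv; time 6.0 d
- south-west: Q 4.00 equiv; time 6.0 d

| run | time / d | Z / % | D / % | G / % |
|---|---|---|---|---|
| Saturday's | 0.833 | 0 | 2.0 | 49.0 |
| Saturday's | 1.67 | 0.6 | 3.5 | 35.0 |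
| Saturday's | 2.50 | 0 | 4.9 | 27.0 |
| Saturday's | 3.00 | 1.9 | 4.0 | 24.3 |
| Saturday's | 4.00 | 1.3 | 3.9 | 22.3 |
| Wednesday's | 0.417 | 0.9 | 2.3 | 36.4 |
| Wednesday's | 1.04 | 4.0 | 4.3 | 13.1 |
| Wednesday's | 2.08 | 7.0 | 10.4 | 3.8 |
| Wednesday's | 3.00 | 10.8 | 14.1 | 2.3 |
| Wednesday's | 4.00 | 10.0 | 23.2 | 1.2 |
| Friday's | 0.417 | 5.6 | 3.7 | 16.5 |
| Friday's | 1.04 | 13.6 | 9.0 | 1.6 |
| Friday's | 2.08 | 23.1 | 19.1 | 0.8 |
| Friday's | 3.00 | 25.4 | 29.0 | 0 |
| Friday's | 4.00 | 25.3 | 37.4 | 0 |

(readings scatter by 1 percentage point)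

- a reading or a percentage of D counts all its forms, free or not
- a reading of G is of its free form alone

* amount of Z at the end, in percent of the G charged, for each flask in turn (south, south-east, south-west)

**What stalls.** In Friday's run D climbs from 29.0 % to 37.4 % between 3.00 d and 4.00 d, while Z reads 25.4 % and 25.3 %. So Z does not follow total D. A reading of D counts all its forms, so I guess that the dissolved part holds steady. When Z stands still, its making and unmaking rates are equal. Dividing one by the other removes time and leaves [Z]/[Q] constant, an apparent equilibrium constant at fixed dissolved D.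

**The ratio.** Q is unread, so I get it from uptake, counting the unread balance as mono adduct X: each reacted G took one Q, each D one more, each Z two more. At 4.00 d that leaves [Q] at 77.8 mM in Friday's run and 27.8 mM in Wednesday's. The plateau ratio r, [Z] over free [Q], reads 0.156 and 0.172, so I carry the mean, 0.164, a reading with its scatter.

**My reckoning.** Supposing for south-east and south-west that G and D stand at Friday's last readings, 0 % and 37.4 %, balance and ratio together give Z of 20.1 % at 3.00 equiv and 32.5 % at 4.00 equiv. Saturday's balance, at 0.91 equiv and 4.00 d, leaves [Q] at 3.26 mM; I use that [Q] for south, at 1.00 equiv, and put south low, near 1.12 %. I raise Q and leave the time at 6.0 d.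

**The forecast.** It gives 2.5 %, 20 % and 31 %, on the ground that “Extra time to 6 d should therefore add little”. At south it stands higher than my figure.

**The flasks.**

    G + Q → X (k = 3.50 × 10⁻⁴ M⁻¹ s⁻¹)
    Q + X → D (k = 3.30 × 10⁻⁵ M⁻¹ s⁻¹)
    Q + D ⇌ Z (K = 78.0 M⁻¹, k = 4.90 × 10⁻⁴ M⁻¹ s⁻¹)
    L ⇌ D, rate k4*(cs4 - [D]) while solid is left; crystals form when [D] > cs4 (solubility = 2.10 mM, k = 6.70 × 10⁻⁴ s⁻¹)
    G + D ⇌ E, settled at all times (K = 11.0 M⁻¹)

South ends at 1.30 %, south-east at 20.1 % and south-west at 32.0 %, within the forecast's tolerance. At 6.00 d south-west holds L 45.9 %, counted in its D of 50.4 %. The forecast's 20 % would stand too high for a far longer south-east run: at 60.0 d south-east has Q at 28.7 % of its charge, r turns that into 14.1 %, and the flask holds Z 14.1 %.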